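**Retrosynthetic overview** (eudesmane numbering: C-4 carbinol, C-5/C-10 ring fusion, C-7 side-chain carbon, C-9 ester carbon)
1. The acrylic acid comes from Pinnick oxidation of an enal unmasked from a dimethyl acetal; the C-9 ester comes from acylation of the axial 9α-alkoxide with (R)-3-methylpentanoyl chloride (made by Cu-catalysed asymmetric ethyl addition to methyl crotonate).
2. The C-7–C-11 bond comes from axial cuprate conjugate addition of a 2-metallated acrolein acetal (from acrolein) to a Δ7-en-9-one; the C-9 carbinol comes from a bulky hydride.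
3. The enone comes from Saegusa oxidation; the 4α-OH comes from Mukaiyama hydration of a C-4 exocyclic methylene.
4. Ring A is formed last, by intramolecular B-alkyl Suzuki–Miyaura coupling (C-3–C-4 bond) of an iodoalkene and an allyl arm held trans on ring B.
5. Ring B is present from the start (2-methylcyclohexenone); C-5 and C-10 are set by Cu-catalysed enantioselective conjugate addition of a 1-silylvinylalane followed by Pd-catalysed allylation of the enolate.

Assumption: in the two ligand-controlled steps (1 and 10) the ligand antipode written is taken to be the one that gives the configuration drawn; if the sense of induction is opposite, the mirror-image ligand is used.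

**Step 1**
Reactants: 1 2-methylcyclohex-2-en-1-one; 2 ethynyltrimethylsilane; 3 prop-2-en-1-yl acetate
Product: 6 (2S,3R)-2-methyl-2-(prop-2-en-1-yl)-3-[1-(trimethylsilyl)ethenyl]cyclohexan-1-one, via diisobutyl[1-(trimethylsilyl)ethenyl]aluminium 4 (not isolated), via diisobutylaluminium enolate 5 (not isolated)
Conditions: 2, i-Bu2AlH, hexanes/THF, 55 °C; then 1, Cu(OTf)2 (5 mol %), (4S,5S)-1-(2,6-diethylphenyl)-4,5-diphenyl-3-(2-sulfonatophenyl)-4,5-dihydroimidazolium (5.5 mol %), THF, −15 °C; then 3 (3 equiv), Pd(PPh3)4 (5 mol %), 0 °C → rt; aq. potassium sodium tartrate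
Reagents that add atoms: none
Why: Proposed new method: the carbene–copper-catalysed enantioselective conjugate addition of the 1-silylvinylalane, so far used only on 3-substituted cycloalkenones, is applied to a 2-methyl, 3-unsubstituted enone, where the sulfonate arm of the carbene binds the alane so that the alkenyl group passes from copper to one face of C-3 of the aluminium-activated enone (the in-plane 2-methyl group does not shield C-3) and sets the C-3 stereocentre, after which the regiodefined tetrasubstituted aluminium enolate, with its bulky 3-substituent pseudoaxial to avoid allylic strain with the 2-methyl group, attacks the π-allylpalladium cation on the opposite face (Tsuji–Trost allylation) and sets the quaternary centre trans; the closest known reaction types are the carbene–copper conjugate addition of silyl-substituted vinylaluminium reagents to 3-methylcyclohexenone and the Pd-catalysed allylation of aluminium enolates formed by Cu-catalysed conjugate addition.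

**Step 2**
Reactants: 6 (2S,3R)-2-methyl-2-(prop-2-en-1-yl)-3-[1-(trimethylsilyl)ethenyl]cyclohexan-1-one
Product: 7 (2S,3R)-3-(1-iodoethenyl)-2-methyl-2-(prop-2-en-1-yl)cyclohexan-1-one
Conditions: N-iodosuccinimide (1.5 equiv), MeCN/ClCH2CN 4:1, 0 °C → rt, dark
Reagents that add atoms: N-iodosuccinimide, O=C1CCC(=O)N1I
Why: Ipso-iododesilylation of the vinylsilane (iodonium attack at the silicon-bearing carbon, β-silyl cation, loss of silicon) gives the 1-iodoalkene, while the monosubstituted alkene and the ketone do not react and neither stereocentre is touched.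

**Step 3**
Reactants: 7 (2S,3R)-3-(1-iodoethenyl)-2-methyl-2-(prop-2-en-1-yl)cyclohexan-1-one
Product: 9 (4aS,8aS)-8a-methyl-5-methylideneoctahydronaphthalen-1(2H)-one, via B-alkyl-9-borabicyclo[3.3.1]nonane 8 (not isolated)
Conditions: 9-BBN (1.3 equiv), THF, 0 °C → rt; then PdCl2(dppf) (10 mol %), AsPh3 (10 mol %), Cs2CO3 (3 equiv), DMF/THF/H2O, 0.01 M, 50 °C
Reagents that add atoms: none
Why: 9-BBN adds anti-Markovnikov to the terminal alkene faster than it reduces the hindered α-quaternary ketone or touches the iodoalkene, and the primary alkylborane then undergoes intramolecular B-alkyl Suzuki–Miyaura cross-coupling with the alkenyl iodide (C-3–C-4 bond, ring A), giving the trans-fused decalone because the two arms are already trans on ring B; no stereocentre is created.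

**Step 4**
Reactants: 9 (4aS,8aS)-8a-methyl-5-methylideneoctahydronaphthalen-1(2H)-one
Product: 11 (4aR,5R,8aS)-5-hydroxy-5,8a-dimethyloctahydronaphthalen-1(2H)-one, via tertiary hydroperoxide 10 (not isolated)
Conditions: Co(acac)2 (20 mol %), PhSiH3 (2 equiv), O2 (1 atm), THF, rt; then PPh3 (1.2 equiv)
Reagents that add atoms: dioxygen, O=O
Why: Mukaiyama hydration, in which hydrogen-atom transfer from a cobalt hydride to the exocyclic methylene gives the tertiary C-5 radical that is trapped by O2 on the α-face because axial approach on the β-face is blocked by the syn-axial angular methyl, so the new C–O bond is equatorial (5R) and the new methyl axial; PPh3 reduces the hydroperoxide and the ketone is untouched.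

**Step 5**
Reactants: 11 (4aR,5R,8aS)-5-hydroxy-5,8a-dimethyloctahydronaphthalen-1(2H)-one
Product: 13 (4aR,5R,8aS)-5,8a-dimethyl-5-[(trimethylsilyl)oxy]-4a,5,6,7,8,8a-hexahydronaphthalen-1(4H)-one, via bis(trimethylsilyl) enol ether 12 (not isolated)
Conditions: TMSOTf (2.5 equiv), Et3N (4 equiv), CH2Cl2, 0 °C; then Pd(OAc)2 (1.05 equiv), MeCN, rt
Reagents that add atoms: trimethylsilyl trifluoromethanesulfonate, C[Si](C)(C)OS(=O)(=O)C(F)(F)F
Why: Saegusa–Ito oxidation, where the ketone can enolise only toward C-2 (the other α-carbon is quaternary) and palladation of the silyl enol ether followed by β-hydride elimination gives the enone, while the tertiary alcohol is silylated in the same operation and so protected for steps 8 to 13; no stereocentre changes.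

**Step 6**
Reactants: 14 prop-2-enal
Product: 16 2,3-dibromo-1,1-dimethoxypropane (racemic), via 2,3-dibromopropanal 15 (not isolated)
Conditions: Br2, CH2Cl2, −10 °C; then HC(OMe)3, MeOH, TsOH (cat.), rt
Reagents that add atoms: bromine, BrBr; trimethyl orthoformate, COC(OC)OC
Why: Alkene bromination followed by acid-catalysed acetalisation with the orthoester as water scavenger gives the protected dibromide, whose racemic stereocentre is destroyed in step 7.

**Step 7**
Reactants: 16 2,3-dibromo-1,1-dimethoxypropane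
Product: 17 2-bromo-3,3-dimethoxyprop-1-ene
Conditions: t-BuOK (1.05 equiv), THF, −20 → 0 °C
Reagents that add atoms: none
Why: E2 dehydrobromination removes the acidic C-2 hydrogen and the primary bromide to give the 2-bromoalkene, and no stereocentre remains.

**Step 8**
Reactants: 13 (4aR,5R,8aS)-5,8a-dimethyl-5-[(trimethylsilyl)oxy]-4a,5,6,7,8,8a-hexahydronaphthalen-1(4H)-one; 17 2-bromo-3,3-dimethoxyprop-1-ene
Product: 21 (3R,4aR,5R,8aS)-3-(3,3-dimethoxyprop-1-en-2-yl)-5,8a-dimethyl-5-[(trimethylsilyl)oxy]octahydronaphthalen-1(2H)-one, via (3,3-dimethoxyprop-1-en-2-yl)lithium 18 (not isolated), via lithium bis(3,3-dimethoxyprop-1-en-2-yl)cuprate 19 (not isolated), via lithium enolate 20 (not isolated)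
Conditions: 17 (2.4 equiv), t-BuLi (4.8 equiv), Et2O, −78 °C; CuBr·SMe2 (1.2 equiv), −78 → −50 °C; then 13, THF, −78 → −40 °C; aq. NH4Cl/NH3
Reagents that add atoms: none
Why: Bromine–lithium exchange and transmetalation give a Gilman alkenylcuprate (an acrolein α-anion equivalent) whose conjugate addition to the trans-fused cyclohexenone goes by axial attack on the α-face (chair-like enolate, anti to the angular methyl), so the new C-3 substituent is axial and cis to H-4a (3R); the acetal and silyl ether are inert.

**Step 9**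
Reactants: 21 (3R,4aR,5R,8aS)-3-(3,3-dimethoxyprop-1-en-2-yl)-5,8a-dimethyl-5-[(trimethylsilyl)oxy]octahydronaphthalen-1(2H)-one
Product: 23 (1R,3R,4aR,5R,8aS)-3-(3,3-dimethoxyprop-1-en-2-yl)-5,8a-dimethyl-5-[(trimethylsilyl)oxy]decahydronaphthalen-1-ol, via potassium alkoxide 22 (not isolated)
Conditions: K(s-Bu)3BH (1.5 equiv), THF, −78 °C; MeOH, aq. NH4Cl
Reagents that add atoms: none
Why: In this potassium tri-sec-butylborohydride reduction the axial approach on the α-face is blocked by the syn-axial C-3 substituent and the reagent is bulky, so hydride arrives equatorially and the alcohol is axial (1R), trans to the angular methyl; the potassium alkoxide is protonated on work-up, and acetal, silyl ether and alkene are inert.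

**Step 10**
Reactants: 24 methyl (2E)-but-2-enoate; 25 ethylmagnesium bromide
Product: 27 methyl (3R)-3-methylpentanoate, via bromomagnesium ester enolate 26 (not isolated)
Conditions: CuBr·SMe2 (5 mol %), (S)-1-[(Rp)-2-(diphenylphosphino)ferrocenyl]ethyldicyclohexylphosphine (6 mol %), t-BuOMe, −75 °C; aq. NH4Cl
Reagents that add atoms: none
Why: Copper–ferrocenyl diphosphine catalysed enantioselective conjugate addition of a Grignard reagent to an α,β-unsaturated ester, in which the ligand decides the face of C-3 attacked by ethyl and sets the (3R) centre.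

**Step 11**
Reactants: 27 methyl (3R)-3-methylpentanoate
Product: 29 (3R)-3-methylpentanoic acid, via lithium (3R)-3-methylpentanoate 28 (not isolated)
Conditions: LiOH, THF/H2O, rt; then 1 M HCl
Reagents that add atoms: lithium hydroxide, [Li+].[OH-]
Why: Saponification of the methyl ester, with the stereocentre β to the carboxyl group and therefore not epimerisable.

**Step 12**
Reactants: 29 (3R)-3-methylpentanoic acid
Product: 30 (3R)-3-methylpentanoyl chloride
Conditions: (COCl)2, DMF (cat.), CH2Cl2, 0 °C → rt
Reagents that add atoms: oxalyl chloride, ClC(=O)C(Cl)=O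
Why: Acid chloride formation through the chloroiminium (Vilsmeier-type) species, with no epimerisable centre.

**Step 13**
Reactants: 23 (1R,3R,4aR,5R,8aS)-3-(3,3-dimethoxyprop-1-en-2-yl)-5,8a-dimethyl-5-[(trimethylsilyl)oxy]decahydronaphthalen-1-ol; 30 (3R)-3-methylpentanoyl chloride
Product: 32 (1R,3R,4aR,5R,8aS)-3-(3,3-dimethoxyprop-1-en-2-yl)-5,8a-dimethyl-5-[(trimethylsilyl)oxy]decahydronaphthalen-1-yl (3R)-3-methylpentanoate, via lithium alkoxide 31 (not isolated)
Conditions: LiN(SiMe3)2 (1.2 equiv), THF, −78 °C; then 30 (1.5 equiv), DMAP (0.2 equiv), −78 °C → rt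
Reagents that add atoms: none
Why: Deprotonation of the purified alcohol gives the lithium alkoxide, whose O-acylation by the acid chloride overcomes the hindrance of the axial neopentyl-type hydroxyl; the only other hydroxyl is masked as its silyl ether, and C-1 keeps its configuration because the C–O bond is not broken.

**Step 14**
Reactants: 32 (1R,3R,4aR,5R,8aS)-3-(3,3-dimethoxyprop-1-en-2-yl)-5,8a-dimethyl-5-[(trimethylsilyl)oxy]decahydronaphthalen-1-yl (3R)-3-methylpentanoate
Product: 33 (1R,3R,4aR,5R,8aS)-5-hydroxy-5,8a-dimethyl-3-(3-oxoprop-1-en-2-yl)decahydronaphthalen-1-yl (3R)-3-methylpentanoate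
Conditions: 0.5 M HCl, THF/H2O, 0 °C → rt
Reagents that add atoms: water, O
Why: Dilute aqueous acid hydrolyses the allylic dimethyl acetal to the 2-substituted acrolein and cleaves the tertiary trimethylsilyl ether, while the secondary ester and the tertiary alcohol survive and no stereocentre is affected.

**Step 15**
Reactants: 33 (1R,3R,4aR,5R,8aS)-5-hydroxy-5,8a-dimethyl-3-(3-oxoprop-1-en-2-yl)decahydronaphthalen-1-yl (3R)-3-methylpentanoate
Product: 34 2-[(2R,4R,4aS,8R,8aR)-8-hydroxy-4a,8-dimethyl-4-{[(3R)-3-methylpentanoyl]oxy}decahydronaphthalen-2-yl]prop-2-enoic acid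
Conditions: NaClO2, NaH2PO4, 2-methylbut-2-ene, t-BuOH/H2O, 0 °C → rt
Reagents that add atoms: sodium chlorite, [Na+].[O-]Cl=O
Why: Pinnick oxidation converts the enal into the acrylic acid without touching the alkene, the ester or the tertiary alcohol, with 2-methylbut-2-ene scavenging hypochlorous acid.

**Compound list**
1 | 2-methylcyclohex-2-en-1-one | CC1=CCCCC1=O | starting material
2 | ethynyltrimethylsilane | C#C[Si](C)(C)C | starting material
3 | prop-2-en-1-yl acetate (allyl acetate) | CC(=O)OCC=C | starting material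
4 | diisobutyl[1-(trimethylsilyl)ethenyl]aluminium | C=C([Si](C)(C)C)[Al](CC(C)C)CC(C)C | intermediate
5 | diisobutylaluminium (3R)-2-methyl-3-[1-(trimethylsilyl)ethenyl]cyclohex-1-en-1-olate | CC1=C(O[Al](CC(C)C)CC(C)C)CCC[C@H]1C(=C)[Si](C)(C)C | intermediate
6 | (2S,3R)-2-methyl-2-(prop-2-en-1-yl)-3-[1-(trimethylsilyl)ethenyl]cyclohexan-1-one | O=C1CCC[C@@H](C(=C)[Si](C)(C)C)[C@]1(C)CC=C | intermediate
7 | (2S,3R)-3-(1-iodoethenyl)-2-methyl-2-(prop-2-en-1-yl)cyclohexan-1-one | O=C1CCC[C@@H](C(=C)I)[C@]1(C)CC=C | intermediate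
8 | (2S,3R)-2-[3-(9-borabicyclo[3.3.1]nonan-9-yl)propyl]-3-(1-iodoethenyl)-2-methylcyclohexan-1-one | O=C1CCC[C@@H](C(=C)I)[C@]1(C)CCCB1C2CCCC1CCC2 | intermediate
9 | (4aS,8aS)-8a-methyl-5-methylideneoctahydronaphthalen-1(2H)-one (trans-fused) | O=C1CCC[C@@H]2[C@]1(C)CCCC2=C | intermediate
10 | (4aR,5R,8aS)-5-hydroperoxy-5,8a-dimethyloctahydronaphthalen-1(2H)-one | O=C1CCC[C@@H]2[C@]1(C)CCC[C@@]2(C)OO | intermediate
11 | (4aR,5R,8aS)-5-hydroxy-5,8a-dimethyloctahydronaphthalen-1(2H)-one | O=C1CCC[C@@H]2[C@]1(C)CCC[C@@]2(C)O | intermediate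
12 | (4aR,5R,8aS)-5,8a-dimethyl-1,5-bis[(trimethylsilyl)oxy]-3,4,4a,5,6,7,8,8a-octahydronaphthalene | C[Si](C)(C)OC1=CCC[C@@H]2[C@]1(C)CCC[C@@]2(C)O[Si](C)(C)C | intermediate
13 | (4aR,5R,8aS)-5,8a-dimethyl-5-[(trimethylsilyl)oxy]-4a,5,6,7,8,8a-hexahydronaphthalen-1(4H)-one | O=C1C=CC[C@@H]2[C@]1(C)CCC[C@@]2(C)O[Si](C)(C)C | intermediate
14 | prop-2-enal (acrolein) | C=CC=O | starting material
15 | 2,3-dibromopropanal (racemic) | O=CC(Br)CBr | intermediate
16 | 2,3-dibromo-1,1-dimethoxypropane (racemic) | COC(OC)C(Br)CBr | intermediate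
17 | 2-bromo-3,3-dimethoxyprop-1-ene | C=C(Br)C(OC)OC | intermediate
18 | (3,3-dimethoxyprop-1-en-2-yl)lithium | [Li]C(=C)C(OC)OC | intermediate
19 | lithium bis(3,3-dimethoxyprop-1-en-2-yl)cuprate | [Li+].C=C([Cu-]C(=C)C(OC)OC)C(OC)OC | intermediate
20 | lithium (3R,4aR,5R,8aS)-3-(3,3-dimethoxyprop-1-en-2-yl)-5,8a-dimethyl-5-[(trimethylsilyl)oxy]-3,4,4a,5,6,7,8,8a-octahydronaphthalen-1-olate | C=C(C(OC)OC)[C@@H]1C[C@@H]2[C@](C)(CCC[C@@]2(C)O[Si](C)(C)C)C(O[Li])=C1 | intermediate
21 | (3R,4aR,5R,8aS)-3-(3,3-dimethoxyprop-1-en-2-yl)-5,8a-dimethyl-5-[(trimethylsilyl)oxy]octahydronaphthalen-1(2H)-one | C=C(C(OC)OC)[C@@H]1C[C@@H]2[C@](C)(CCC[C@@]2(C)O[Si](C)(C)C)C(=O)C1 | intermediate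
22 | potassium (1R,3R,4aR,5R,8aS)-3-(3,3-dimethoxyprop-1-en-2-yl)-5,8a-dimethyl-5-[(trimethylsilyl)oxy]decahydronaphthalen-1-olate | C=C(C(OC)OC)[C@@H]1C[C@@H]2[C@](C)(CCC[C@@]2(C)O[Si](C)(C)C)[C@H](O[K])C1 | intermediate
23 | (1R,3R,4aR,5R,8aS)-3-(3,3-dimethoxyprop-1-en-2-yl)-5,8a-dimethyl-5-[(trimethylsilyl)oxy]decahydronaphthalen-1-ol | C=C(C(OC)OC)[C@@H]1C[C@@H]2[C@](C)(CCC[C@@]2(C)O[Si](C)(C)C)[C@H](O)C1 | intermediate
24 | methyl (2E)-but-2-enoate | C/C=C/C(=O)OC | starting material
25 | ethylmagnesium bromide | CC[Mg]Br | starting material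
26 | bromo{[(3R)-1-methoxy-3-methylpent-1-en-1-yl]oxy}magnesium | COC(O[Mg]Br)=C[C@H](C)CC | intermediate
27 | methyl (3R)-3-methylpentanoate | COC(=O)C[C@H](C)CC | intermediate
28 | lithium (3R)-3-methylpentanoate | [Li+].[O-]C(=O)C[C@H](C)CC | intermediate
29 | (3R)-3-methylpentanoic acid | OC(=O)C[C@H](C)CC | intermediate
30 | (3R)-3-methylpentanoyl chloride | ClC(=O)C[C@H](C)CC | intermediate
31 | lithium (1R,3R,4aR,5R,8aS)-3-(3,3-dimethoxyprop-1-en-2-yl)-5,8a-dimethyl-5-[(trimethylsilyl)oxy]decahydronaphthalen-1-olate | C=C(C(OC)OC)[C@@H]1C[C@@H]2[C@](C)(CCC[C@@]2(C)O[Si](C)(C)C)[C@H](O[Li])C1 | intermediate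
32 | (1R,3R,4aR,5R,8aS)-3-(3,3-dimethoxyprop-1-en-2-yl)-5,8a-dimethyl-5-[(trimethylsilyl)oxy]decahydronaphthalen-1-yl (3R)-3-methylpentanoate | C=C(C(OC)OC)[C@@H]1C[C@@H]2[C@](C)(CCC[C@@]2(C)O[Si](C)(C)C)[C@H](OC(=O)C[C@H](C)CC)C1 | intermediate
33 | (1R,3R,4aR,5R,8aS)-5-hydroxy-5,8a-dimethyl-3-(3-oxoprop-1-en-2-yl)decahydronaphthalen-1-yl (3R)-3-methylpentanoate | C=C(C=O)[C@@H]1C[C@@H]2[C@](C)(CCC[C@@]2(C)O)[C@H](OC(=O)C[C@H](C)CC)C1 | intermediate
34 | 2-[(2R,4R,4aS,8R,8aR)-8-hydroxy-4a,8-dimethyl-4-{[(3R)-3-methylpentanoyl]oxy}decahydronaphthalen-2-yl]prop-2-enoic acid | C=C(C(=O)O)[C@@H]1C[C@@H]2[C@](C)(CCC[C@@]2(C)O)[C@H](OC(=O)C[C@H](C)CC)C1 | target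

**Total step count:** 15.
**Longest linear sequence:** 10 (steps 1, 2, 3, 4, 5, 8, 9, 13, 14, 15). Steps 6–7 (side-chain reagent) and 10–12 (acyl chloride) are side branches.

**Steps most likely to fail, with fallbacks**

Step 1 (the proposed new step). The catalyst may give low turnover or low enantioselectivity on the 2-methyl enone, or the aluminium enolate may allylate poorly at the quaternary carbon. The fallback uses known chemistry, sets out from 1 and comes back at 6. (1-Bromoethenyl)trimethylsilane F1 is converted with magnesium in THF into [1-(trimethylsilyl)ethenyl]magnesium bromide F2. This is added to 1 with CuBr·SMe2 (10 mol %) at −40 °C to give the racemic bromomagnesium enolate F3. Allyl bromide and DMPU then alkylate it anti to the 3-substituent to give the racemic trans ketone F4. The enantiomers are separated by preparative supercritical-fluid chromatography on a chiral stationary phase, and the (2S,3R) enantiomer is 6.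

Step 3. 9-BBN may partly reduce the ketone, or the ring-closing cross-coupling may be slow against protodeboronation. The fallback sets out from 7 and comes back at 9 without boron or palladium. Bu3SnH (1.2 equiv, syringe pump) with AIBN in benzene at 80 °C and 0.005 M generates the 1-alkenyl radical from the iodide. It closes onto the terminal alkene either 6-endo directly or 5-exo followed by homoallyl–cyclopropylcarbinyl ring expansion at low stannane concentration. Both paths give the methylenecyclohexane ring of 9. This fallback makes no new compound (entry F0).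

Step 4. The radical may be trapped from both faces, giving a mixture of C-5 epimers. The fallback sets out from 9 and comes back at 11 by ionic chemistry. m-CPBA with NaHCO3 in CH2Cl2 at 0 °C epoxidises the exocyclic alkene from the α-face to give the spiro-epoxide F5. LiAlH4 in THF opens the epoxide at its primary carbon and also reduces the ketone, giving the diol F6 as a mixture of C-1 epimers. Dess–Martin periodinane re-oxidises the secondary alcohol only, giving 11.

**Further compounds**
F1 | step 1 | (1-bromoethenyl)trimethylsilane | C=C(Br)[Si](C)(C)C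
F2 | step 1 | [1-(trimethylsilyl)ethenyl]magnesium bromide | C=C([Si](C)(C)C)[Mg]Br
F3 | step 1 | bromomagnesium 2-methyl-3-[1-(trimethylsilyl)ethenyl]cyclohex-1-en-1-olate (racemic) | CC1=C(O[Mg]Br)CCCC1C(=C)[Si](C)(C)C
F4 | step 1 | racemic trans-2-methyl-2-(prop-2-en-1-yl)-3-[1-(trimethylsilyl)ethenyl]cyclohexan-1-one (6 plus its mirror image) | O=C1CCC[C@@H](C(=C)[Si](C)(C)C)[C@]1(C)CC=C.O=C1CCC[C@H](C(=C)[Si](C)(C)C)[C@@]1(C)CC=C
F0 | step 3 | none | none
F5 | step 4 | (4aR,5R,8aS)-8a-methyloctahydro-1H-spiro[naphthalene-5,2'-oxiran]-1-one (epoxide oxygen on the α-face, trans to the angular methyl) | O=C1CCC[C@@H]2[C@]1(C)CCC[C@@]2(C3)O3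
F6 | step 4 | (4aR,5R,8aS)-5,8a-dimethyldecahydronaphthalene-1,5-diol (both C-1 epimers) | OC1CCC[C@@H]2[C@]1(C)CCC[C@@]2(C)O
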